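**Your hunch.** Each bit of product, I assume, costs one bit of scavenger, and you suspect that this flask, charged short of scavenger, runs out of it by 1.0 h. Here is the quick number.

in all of them: gas 8.6 mM (held)

| flask | starting material | scavenger | remark | time |
|---|---|---|---|---|
| elm | 0.014 M | 0.0168 M | run made earlier |  |
| oak | 0.032 M | 0.0168 M | run made earlier |  |
| birch | 0.021 M | 0.0084 M | run made earlier |  |
| flask | 0.021 M | 0.0168 M |  | 1.0 h |

| run | time / min | starting material / % | product / % |
|---|---|---|---|
| elm | 8.00 | 98.6 | 4.6 |
| elm | 15.0 | 94.3 | 3.4 |
| elm | 25.0 | 93.0 | 7.2 |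
| elm | 30.0 | 90.3 | 7.1 |
| elm | 40.0 | 90.3 | 12.4 |
| elm | 50.0 | 86.6 | 14.8 |
| elm | 60.0 | 82.4 | 17.5 |
| oak | 5.00 | 99.2 | 0.1 |
| oak | 8.00 | 96.5 | 2.8 |
| oak | 12.0 | 95.5 | 3.7 |
| oak | 15.0 | 94.1 | 4.4 |
| oak | 25.0 | 91.5 | 6.5 |
| oak | 40.0 | 87.9 | 10.8 |
| oak | 60.0 | 81.1 | 16.0 |
| birch | 5.00 | 98.7 | 1.7 |
| birch | 10.0 | 96.7 | 3.7 |
| birch | 15.0 | 94.9 | 4.5 |
| birch | 30.0 | 89.5 | 11.0 |
| birch | 60.0 | 82.6 | 17.8 |

(readings scatter by 1 percentage point)

* part of the starting material that has reacted at 1.0 h
* share of the unused partner that is free and not bound as idle adduct, at 1.0 h

- the analysis behind the earlier runs scatters by 1 percentage point, standard deviation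
- at the start none of the gas is in solution
- the earlier runs do not show how much of partner is bound; that part of a forecast is a guess

**The balance.** Take the cover, 0.800 in this flask: the scavenger charge as a fraction of the starting-material charge, in equivalents. On my assumption, the reacted fraction divided by the cover is the fraction of its own charge the scavenger has spent.

**The runs.** Elm, oak and birch had covers of 1.20, 0.525 and 0.400, yet by 60.0 min they had lost 18.0 % of their starting material on average, each within the scatter of 1 percentage point. Birch's cover, lower than the other two, still stands above that loss.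

**My number.** I commit to 18.0 % for this flask, which spends 22.5 % of its scavenger. That loss stays below the cover, so on this balance I expect this flask still to hold scavenger at 1.0 h. The runs do not show the free share of partner, so I give no figure for it.

**The forecast.** It said 18 % (16.5 % to 19.5 %) and a free share of 50 % (10 % to 90 %), the latter “essentially a guess”.

**The flask.** It gives 17.3 % reacted and >99.9 % free.

    starting material + partner + released group → product + 2 released group (k = 1680 /M²/min)
    starting material + partner → product + released group (k = 0.364 /M/min)
    partner + released group ⇌ idle adduct, settled at all times (K = 37.9 /M)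
    scavenger + released group → scavenged by-product (k = 1570 /M/min)
    gas ⇌ partner, rate k5*(csat - [partner]) (kL = 27.5 /min)

**The check.** Dividing 17.3 % by the cover of 0.800 leaves 78.4 % of the scavenger, and the flask holds 78 %. At 1.00 h the plain step from starting material and partner used starting material 81 times as fast as the step that also needs released group. Released group then stood at 2.66 × 10⁻⁶ M and idle adduct at 8.67 × 10⁻⁷ M, beside 0.00860 M of partner.

**The neighbour.** With 0.0067 M of scavenger the cover is 0.319, so a loss of 18.0 % should leave 43.6 % of that flask's scavenger. The neighbour flask gives 17.7 % reacted and 45 % of its scavenger left.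

(The readings stem from a simulated flask from invented constants, and the scatter is random.)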